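**Retrosynthetic overview**
1. Target 26 ⇒ 23 by C9–O acylation with angelic acid; 23 ⇒ β-hydroxy ketone 20 + methacrolein by an Evans–Tishchenko step that makes the C7–O–acyl bond and the C9 carbinol (key step, new).
2. 20 ⇒ dienedione 18 by reagent-controlled C7–O introduction (Cu–B addition, oxidation); 18 ⇒ 17 by allylic C–H oxidation. All core oxygens are put on a finished carbon skeleton.
3. 16 ⇒ enone 12 by a γ-selective vinylogous aldol onto the cyclobutanone (C5–C6 bond) and Barton–McCombie removal of the C5 oxygen.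
4. 12 ⇒ vinyl ketone 7 + isobutyraldehyde (Wacker, aldol condensation); 7 ⇒ trienoic acid 4 by intramolecular vinylketene–alkene [2+2]; 4 ⇒ methyl geranate.
5. Ring order: cyclobutane and six-membered ring together (step 3), then the seven-membered ring (step 6).

Assumption: tricycles carry longipinane numbering (C1 enone carbonyl, C2=C3(CH3, C15), C4, C5, C6(CH3)2, C7, C8, C9, C10(CH3), C11), and 7, 8 and 10–18 are racemic, named and drawn as the enantiomer that leads to the target.

**Route**

Step 1
Reactants: 1 methyl (2E)-3,7-dimethylocta-2,6-dienoate (methyl geranate)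
Product: 2 methyl (2E,6E)-3,7-dimethyl-8-oxoocta-2,6-dienoate
Conditions: SeO2 (1.2 equiv), 1,4-dioxane, 80 °C
Reagents that add atoms: selenium dioxide, O=[Se]=O
Why: Riley allylic oxidation (ene reaction, then [2,3]-shift) takes the (E)-methyl of the electron-rich 6,7-alkene to the (E)-enal, while the conjugated 2,3-alkene is too electron-poor to react, and no stereocentre is formed.

Step 2
Reactants: 2 methyl (2E,6E)-3,7-dimethyl-8-oxoocta-2,6-dienoate
Product: 4 (2E,6E)-3,7-dimethylnona-2,6,8-trienoic acid, via triene methyl ester 3 (not isolated)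
Conditions: Ph3PCH3Br, KOt-Bu, THF, 0 °C; then LiOH, MeOH/H2O, 40 °C; HCl work-up
Reagents that add atoms: methylenetriphenylphosphorane, C=P(c1ccccc1)(c1ccccc1)c1ccccc1; lithium hydroxide, [Li+].[OH-]
Why: Wittig methylenation of the aldehyde (the enoate is inert to the ylide at 0 °C) gives the 1,3-diene with the 6E geometry untouched, and saponification in the same flask lets the acid be extracted away from Ph3PO.

Step 3
Reactants: 4 (2E,6E)-3,7-dimethylnona-2,6,8-trienoic acid
Product: 7 (±)-7-ethenyl-7-methyl-2-methylidenebicyclo[3.1.1]heptan-6-one (ethenyl anti to the C2–C4 bridge), via acid chloride 5 (not isolated), via vinylketene 6 (not isolated)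
Conditions: (COCl)2, PhH, rt; then Et3N, PhMe, reflux, slow addition (0.01 M)
Reagents that add atoms: none
Why: Intramolecular vinylketene–alkene [2+2] cycloaddition (Snider type): Et3N forms the vinylketene by γ-deprotonation, its carbonyl carbon bonds to the CH end of the alkene and its α-carbon to the fully substituted end, which closes the cyclobutane and the six-membered ring at once, and suprafacial addition to the 6E alkene puts the vinyl group anti and the methyl syn to the three-carbon bridge, so the relative configuration of the later C4, C10 and C11 is set (racemic).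

Step 4
Reactants: 7 (±)-7-ethenyl-7-methyl-2-methylidenebicyclo[3.1.1]heptan-6-one
Product: 8 (±)-7-acetyl-7-methyl-2-methylidenebicyclo[3.1.1]heptan-6-one
Conditions: PdCl2 (10 mol%), CuCl, O2 (1 atm), DMF/H2O 7:1, rt
Reagents that add atoms: water, O
Why: Tsuji–Wacker oxidation with Markovnikov hydroxypalladation of the monosubstituted vinyl group gives the methyl ketone, the 1,1-disubstituted exocyclic alkene reacting much more slowly.

Step 5
Reactants: 8 (±)-7-acetyl-7-methyl-2-methylidenebicyclo[3.1.1]heptan-6-one; 9 isobutyraldehyde (2-methylpropanal)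
Product: 12 (±)-7-methyl-2-methylidene-7-[(2E)-4-methylpent-2-enoyl]bicyclo[3.1.1]heptan-6-one, via aldol adduct 10 (not isolated), via aldol mesylate 11 (not isolated)
Conditions: LDA, THF, −78 °C; 9; then MsCl, −78 → 0 °C; DBU, rt
Reagents that add atoms: isobutyraldehyde, CC(C)C=O
Why: Directed aldol condensation: the acetyl CH3 is the only enolisable position (C7 is quaternary, the cyclobutanone is flanked by bridgeheads), and mesylation with E1cB elimination gives the (E)-enone that brings in C6, C7 and the gem-dimethyl group.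

Step 6
Reactants: 12 (±)-7-methyl-2-methylidene-7-[(2E)-4-methylpent-2-enoyl]bicyclo[3.1.1]heptan-6-one
Product: 15 (±)-S-methyl O-(9-oxolongipina-3(15),7-dien-5-yl) carbonodithioate, via potassium alkoxide 13 (not isolated), via potassium xanthate 14 (not isolated)
Conditions: KHMDS, THF, −78 → 0 °C; CS2, 0 °C; MeI, rt
Reagents that add atoms: carbon disulfide, S=C=S; iodomethane, CI
Why: Intramolecular vinylogous aldol addition: with no α′-hydrogen the base removes the γ-hydrogen of the isopropyl group, and the dienolate attacks the strained cyclobutanone through its γ-carbon (α-attack would give a bicyclo[2.1.1]hexane) on the face anti to the three-carbon bridge, where the tether sits, which closes the seven-membered ring and fixes C5 with C6 on the side of the C9 bridge, and CS2/MeI trap the alkoxide as the xanthate before it can revert.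

Step 7
Reactants: 15 (±)-S-methyl O-(9-oxolongipina-3(15),7-dien-5-yl) carbonodithioate
Product: 16 (±)-longipina-3(15),7-dien-9-one
Conditions: n-Bu3SnH, AIBN (cat.), PhMe, 100 °C
Reagents that add atoms: none
Why: Barton–McCombie deoxygenation: the tertiary cyclobutyl radical cannot invert because C6 is tied into the seven-membered ring, so hydrogen enters where oxygen left and H-5 ends on the side of the C1–C3 bridge as in the target, and Chugaev elimination is impossible because the only β-hydrogens are at bridgeheads.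

Step 8
Reactants: 16 (±)-longipina-3(15),7-dien-9-one
Product: 17 (±)-longipina-2,7-dien-9-one
Conditions: RhCl3·3H2O (5 mol%), EtOH, 75 °C
Reagents that add atoms: none
Why: Rh–H addition and β-hydride elimination move the exocyclic alkene into the ring to the more stable trisubstituted isomer (the β- to α-pinene relationship), with no stereocentre affected.

Step 9
Reactants: 17 (±)-longipina-2,7-dien-9-one
Product: 18 (±)-longipina-2,7-diene-1,9-dione
Conditions: CrO3, 3,5-dimethylpyrazole, CH2Cl2, −20 °C
Reagents that add atoms: chromium trioxide, O=[Cr](=O)=O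
Why: Allylic C–H oxidation with the CrO3·3,5-dimethylpyrazole complex forms the C1 carbonyl at the only secondary allylic position, as in α-pinene to verbenone, since the C4 bridgehead cannot react and the cycloheptenone has no allylic hydrogen.

Step 10
Reactants: 18 (±)-longipina-2,7-diene-1,9-dione
Product: 20 (4R,5S,7R,10R,11R)-7-hydroxylongipin-2-ene-1,9-dione, via boryl ketone 19 (not isolated)
Conditions: B2pin2, CuCl (5 mol%), NaOt-Bu (cat.), Josiphos-type ligand (enantiomer giving 7R), MeOH, THF, rt; then NaBO3·4H2O, THF/H2O, 0 °C; chromatography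
Reagents that add atoms: sodium perborate, [Na+].[Na+].O[B-]1(O)OO[B-](O)(O)OO1
Why: Copper-catalysed enantioselective conjugate borylation followed by stereoretentive C–B oxidation: the two faces of the cycloheptenone differ only through the remote enone bridge, so the ligand alone decides and makes C7–O with the 7R configuration in both enantiomers of 18, which turns the racemate into two diastereomers of which the (4R,5S,10R,11R) one is 20 (at most 50%), while the β,β-disubstituted C1 enone is inert.

Step 11
Reactants: 20 (4R,5S,7R,10R,11R)-7-hydroxylongipin-2-ene-1,9-dione; 21 methacrolein (2-methylprop-2-enal)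
Product: 23 (4R,5S,7R,9R,10R,11R)-9-hydroxy-1-oxolongipin-2-en-7-yl 2-methylprop-2-enoate, via hemiacetal 22 (not isolated)
Conditions: SmI2 (20 mol%), 21 (6 equiv), THF, −10 °C, dark
Reagents that add atoms: methacrolein, CC(=C)C=O
Why: Proposed new method: an Evans–Tishchenko reduction run with an α-branched enal (methacrolein) as hydride donor, so that the acyl group left on O7 is the methacrylate itself, on a β-hydroxy cycloheptanone whose carbinol and carbonyl are both neopentylic; the Sm(III) alkoxide of 20 adds 1,2 to methacrolein, samarium bridges the hemiacetal oxygen and the C9 carbonyl, and the hemiacetal C–H shifts as hydride through a six-membered chair-like transition state onto the carbonyl face syn to O7, which forms the C7–O–acyl bond and sets C9 trans to O7 (9R), the gain of ester conjugation making the shift irreversible while oxa-Michael addition to the enal is reversible; the closest known reaction is the SmI2-catalysed Evans–Tishchenko reduction with saturated or aromatic aldehydes.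

Step 12
Reactants: 23 (4R,5S,7R,9R,10R,11R)-9-hydroxy-1-oxolongipin-2-en-7-yl 2-methylprop-2-enoate; 24 angelic acid ((2Z)-2-methylbut-2-enoic acid)
Product: 26 (4R,5S,7R,9R,10R,11R)-7-[(2-methylprop-2-enoyl)oxy]-1-oxolongipin-2-en-9-yl (2Z)-2-methylbut-2-enoate, via mixed anhydride 25 (not isolated)
Conditions: 24, 2,4,6-Cl3C6H2COCl, Et3N, PhMe, rt; then 23, DMAP, 80 °C
Reagents that add atoms: angelic acid, C/C=C(/C)C(=O)O
Why: Yamaguchi esterification through the mixed anhydride acylates the hindered C9 hydroxyl under conditions that keep the (Z)-geometry of the angelate, and no stereocentre is touched.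

**Compound list**
1 | methyl (2E)-3,7-dimethylocta-2,6-dienoate (methyl geranate) | COC(=O)/C=C(\C)CCC=C(C)C | starting material
2 | methyl (2E,6E)-3,7-dimethyl-8-oxoocta-2,6-dienoate | COC(=O)/C=C(\C)CC/C=C(\C)C=O | intermediate
3 | methyl (2E,6E)-3,7-dimethylnona-2,6,8-trienoate | COC(=O)/C=C(\C)CC/C=C(\C)C=C | intermediate (not isolated)
4 | (2E,6E)-3,7-dimethylnona-2,6,8-trienoic acid | OC(=O)/C=C(\C)CC/C=C(\C)C=C | intermediate
5 | (2E,6E)-3,7-dimethylnona-2,6,8-trienoyl chloride | ClC(=O)/C=C(\C)CC/C=C(\C)C=C | intermediate (not isolated)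
6 | (6E)-7-methyl-3-methylidenenona-1,6,8-trien-1-one (vinylketene) | O=C=CC(=C)CC/C=C(\C)C=C | intermediate (not isolated)
7 | (±)-7-ethenyl-7-methyl-2-methylidenebicyclo[3.1.1]heptan-6-one, ethenyl anti and methyl syn to the C2–C4 bridge | C=C[C@@]1(C)[C@@H]2CCC(=C)[C@H]1C2=O | intermediate
8 | (±)-7-acetyl-7-methyl-2-methylidenebicyclo[3.1.1]heptan-6-one, acetyl anti to the C2–C4 bridge | CC(=O)[C@@]1(C)[C@@H]2CCC(=C)[C@H]1C2=O | intermediate
9 | isobutyraldehyde (2-methylpropanal) | CC(C)C=O | starting material
10 | (±)-7-(3-hydroxy-4-methylpentanoyl)-7-methyl-2-methylidenebicyclo[3.1.1]heptan-6-one, carbinol epimers (as lithium aldolate) | CC(C)C(O)CC(=O)[C@@]1(C)[C@@H]2CCC(=C)[C@H]1C2=O | intermediate (not isolated)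
11 | methanesulfonate of 10 | CC(C)C(OS(C)(=O)=O)CC(=O)[C@@]1(C)[C@@H]2CCC(=C)[C@H]1C2=O | intermediate (not isolated)
12 | (±)-7-methyl-2-methylidene-7-[(2E)-4-methylpent-2-enoyl]bicyclo[3.1.1]heptan-6-one | CC(C)/C=C/C(=O)[C@@]1(C)[C@@H]2CCC(=C)[C@H]1C2=O | intermediate
13 | potassium (±)-9-oxolongipina-3(15),7-dien-5-olate, O-5 on the side of the C1–C3 bridge | C1=CC(=O)[C@@]2(C)[C@@H]3CCC(=C)[C@H]2[C@]3([O-])C1(C)C.[K+] | intermediate (not isolated)
14 | potassium (±)-O-(9-oxolongipina-3(15),7-dien-5-yl) carbonodithioate | C1=CC(=O)[C@@]2(C)[C@@H]3CCC(=C)[C@H]2[C@]3(OC(=S)[S-])C1(C)C.[K+] | intermediate (not isolated)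
15 | (±)-S-methyl O-(9-oxolongipina-3(15),7-dien-5-yl) carbonodithioate | C1=CC(=O)[C@@]2(C)[C@@H]3CCC(=C)[C@H]2[C@]3(OC(=S)SC)C1(C)C | intermediate
16 | (±)-longipina-3(15),7-dien-9-one, ring fusion as in the target | C1=CC(=O)[C@@]2(C)[C@@H]3CCC(=C)[C@H]2[C@@H]3C1(C)C | intermediate
17 | (±)-longipina-2,7-dien-9-one | C1=CC(=O)[C@@]2(C)[C@@H]3CC=C(C)[C@H]2[C@@H]3C1(C)C | intermediate
18 | (±)-longipina-2,7-diene-1,9-dione, drawn as (4R,5S,10R,11R) | C1=CC(=O)[C@@]2(C)[C@@H]3C(=O)C=C(C)[C@H]2[C@@H]3C1(C)C | intermediate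
19 | (4R,5S,10R,11R)-7-(4,4,5,5-tetramethyl-1,3,2-dioxaborolan-2-yl)longipin-2-ene-1,9-dione, boron where the 7R oxygen will stand | CC4(C)OB(OC4(C)C)[C@@H]1CC(=O)[C@@]2(C)[C@@H]3C(=O)C=C(C)[C@H]2[C@@H]3C1(C)C | intermediate (not isolated)
20 | (4R,5S,7R,10R,11R)-7-hydroxylongipin-2-ene-1,9-dione | O[C@@H]1CC(=O)[C@@]2(C)[C@@H]3C(=O)C=C(C)[C@H]2[C@@H]3C1(C)C | intermediate
21 | methacrolein (2-methylprop-2-enal) | CC(=C)C=O | starting material
22 | O7-(1-hydroxy-2-methylprop-2-enyl) hemiacetal of 20 (samarium-bound) | CC(=C)C(O)O[C@@H]1CC(=O)[C@@]2(C)[C@@H]3C(=O)C=C(C)[C@H]2[C@@H]3C1(C)C | intermediate (not isolated)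
23 | (4R,5S,7R,9R,10R,11R)-9-hydroxy-1-oxolongipin-2-en-7-yl 2-methylprop-2-enoate | CC(=C)C(=O)O[C@@H]1C[C@@H](O)[C@@]2(C)[C@@H]3C(=O)C=C(C)[C@H]2[C@@H]3C1(C)C | intermediate
24 | angelic acid, (2Z)-2-methylbut-2-enoic acid | C/C=C(/C)C(=O)O | starting material
25 | (2Z)-2-methylbut-2-enoic 2,4,6-trichlorobenzoic anhydride | C/C=C(/C)C(=O)OC(=O)c1c(Cl)cc(Cl)cc1Cl | intermediate (not isolated)
26 | (4R,5S,7R,9R,10R,11R)-7-[(2-methylprop-2-enoyl)oxy]-1-oxolongipin-2-en-9-yl (2Z)-2-methylbut-2-enoate | C=C(C)C(=O)O[C@@H]1C[C@@H](OC(=O)/C(C)=C\C)[C@@]2(C)[C@@H]3C(=O)C=C(C)[C@H]2[C@@H]3C1(C)C | target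

**Count and risks**
Total: 12 steps. Longest linear sequence: 12 steps (from 1).

Step 6 (vinylogous aldol ring closure with xanthate trapping) may not favour the cyclised alkoxide. The fallback sets out from 7 and closes the ring before the oxygen is removed: isobutyronitrile/LDA adds to the cyclobutanone from the face anti to the three-carbon bridge to give the hydroxy nitrile F1, DIBAL-H and aqueous acid give the hydroxy aldehyde F2, Wacker oxidation gives the keto aldehyde F3, and piperidinium acetate closes the seven-membered enone by intramolecular aldol condensation to the tertiary alcohol F4 (the protonated form of 13). NaH, CS2 and MeI then give 15, where the route is rejoined.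

Step 10 (ligand-controlled borylation next to a quaternary carbon, with separation of two closely related diastereomers) may be slow or poorly selective. The fallback sets out from 18 and forms the C7–O bond directly: amine-salt-catalysed asymmetric Weitz–Scheffer epoxidation (9-amino-9-deoxy-epi-quinine salt, aqueous H2O2) gives the epoxy ketone F5, the epoxide from the other enantiomer being removed at this stage. SmI2 in THF/MeOH at −90 °C cleaves the Cα–O bond and returns to the route at 20.

Step 11 (the new step) may suffer from methacrolein polymerisation, oxa-Michael addition or retro-aldol epimerisation at C7. The fallback uses known chemistry and sets out from 20: the standard Evans–Tishchenko reduction with acetaldehyde (SmI2 cat.) gives the 7-acetate F6, Yamaguchi esterification with angelic acid gives the acetate angelate F7, and guanidine in MeOH removes only the acetate to give the 7-hydroxy angelate F8. Methacrylic anhydride with DMAP then gives 26, where the route is rejoined.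

**Further compounds**
F1 | step 6 | (±)-2-(7-ethenyl-6-hydroxy-7-methyl-2-methylidenebicyclo[3.1.1]heptan-6-yl)-2-methylpropanenitrile, OH on the side of the C2–C4 bridge | C=C[C@@]1(C)[C@@H]2CCC(=C)[C@H]1[C@]2(O)C(C)(C)C#N
F2 | step 6 | (±)-2-(7-ethenyl-6-hydroxy-7-methyl-2-methylidenebicyclo[3.1.1]heptan-6-yl)-2-methylpropanal | C=C[C@@]1(C)[C@@H]2CCC(=C)[C@H]1[C@]2(O)C(C)(C)C=O
F3 | step 6 | (±)-2-(7-acetyl-6-hydroxy-7-methyl-2-methylidenebicyclo[3.1.1]heptan-6-yl)-2-methylpropanal | CC(=O)[C@@]1(C)[C@@H]2CCC(=C)[C@H]1[C@]2(O)C(C)(C)C=O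
F4 | step 6 | (±)-5-hydroxylongipina-3(15),7-dien-9-one | C1=CC(=O)[C@@]2(C)[C@@H]3CCC(=C)[C@H]2[C@]3(O)C1(C)C
F5 | step 10 | (4R,5S,7S,8S,10R,11R)-7,8-epoxylongipin-2-ene-1,9-dione | O1[C@@H]2[C@H]1C(=O)[C@@]3(C)[C@@H]4C(=O)C=C(C)[C@H]3[C@@H]4C2(C)C
F6 | step 11 | (4R,5S,7R,9R,10R,11R)-9-hydroxy-1-oxolongipin-2-en-7-yl acetate | CC(=O)O[C@@H]1C[C@@H](O)[C@@]2(C)[C@@H]3C(=O)C=C(C)[C@H]2[C@@H]3C1(C)C
F7 | step 11 | (4R,5S,7R,9R,10R,11R)-7-acetoxy-1-oxolongipin-2-en-9-yl (2Z)-2-methylbut-2-enoate | CC(=O)O[C@@H]1C[C@@H](OC(=O)/C(C)=C\C)[C@@]2(C)[C@@H]3C(=O)C=C(C)[C@H]2[C@@H]3C1(C)C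
F8 | step 11 | (4R,5S,7R,9R,10R,11R)-7-hydroxy-1-oxolongipin-2-en-9-yl (2Z)-2-methylbut-2-enoate | O[C@@H]1C[C@@H](OC(=O)/C(C)=C\C)[C@@]2(C)[C@@H]3C(=O)C=C(C)[C@H]2[C@@H]3C1(C)C
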